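The C6–O bond of the γ-lactone is the basis of the plan: it is made by intramolecular acidolysis of an oxygen bridge between C6 and C9. The target's lactone oxygen on C6 and hydroxyl on C9 are 1,4-trans across the cycloheptane, the signature of an 8-oxabicyclo[3.2.1]octane opened with inversion at one bridgehead. In one operation the endo acrylic acid on C7 displaces the bridge at C6, closing the cis-fused lactone, unveiling the seven-membered ring and releasing the C9 hydroxyl. The precursor is an oxabicycle from an enantioselective rhodium-carbenoid (4+3) annulation of a 3-furylmalonate, whose convex face then relays the centres C7, C10, C5 and C1.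

Key step: step 14

Remarks
- Numbering: target atoms carry xanthanolide locants. C1 is the ring carbinol bearing the side chain (C2 ketone, C3, C4 carbinol, C15 methyl), C5 bears the 2-methylbutanoate, C6 the lactone oxygen, C7 the C11(=C13H2)–C12 unit, C8 is CH2, C9 is CHOH, C10 bears the methyl. The target is 1S,4S,5S,6R,7S,9R,10S with an (R)-2-methylbutanoate.
- In the bicycles, β is the face of the oxygen bridge (exo) and α the opposite face (endo). Positions 1, 2, 3, 4, 5, 6, 7 of the 8-oxabicyclo[3.2.1]octane names correspond to C9, C10, C1, C5, C6, C7, C8.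
- Rh2(PTAD)4 is used as the enantiomer that delivers the drawn configuration of the oxabicycle.

Step 1
Reactants: 1 3-bromofuran; 2 di-tert-butyl propanedioate
Product: 3 di-tert-butyl 2-(furan-3-yl)propanedioate
Conditions: NaH, Pd(dba)2 (2 mol %), P(t-Bu)3 (4 mol %), THF, 70 °C
Reagents that add atoms: none
Why: Palladium-catalysed α-arylation of a malonate enolate is established for heteroaryl bromides with the bulky electron-rich P(t-Bu)3, and the tert-butyl esters suppress a second arylation.

Step 2
Reactants: 4 benzyl 3-oxobutanoate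
Product: 5 benzyl 2-diazo-3-oxobutanoate
Conditions: 4-acetamidobenzenesulfonyl azide, Et3N, MeCN, 0 °C → rt
Reagents that add atoms: 4-acetamidobenzenesulfonyl azide, CC(=O)Nc1ccc(cc1)S(=O)(=O)N=[N+]=[N-]
Why: Regitz diazo transfer to the acidic methylene of a β-keto ester.

Step 3
Reactants: 5 benzyl 2-diazo-3-oxobutanoate
Product: 6 benzyl 3-[(tert-butyldimethylsilyl)oxy]-2-diazobut-3-enoate
Conditions: TBSOTf, Et3N, CH2Cl2, 0 °C
Reagents that add atoms: tert-butyldimethylsilyl trifluoromethanesulfonate, CC(C)(C)[Si](C)(C)OS(=O)(=O)C(F)(F)F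
Why: Soft enolisation and O-silylation of the acetyl group (silyl enol ether formation) gives the 2-siloxyvinyl diazoacetate that serves as donor/acceptor carbenoid precursor.

Step 4
Reactants: 3 di-tert-butyl 2-(furan-3-yl)propanedioate; 6 benzyl 3-[(tert-butyldimethylsilyl)oxy]-2-diazobut-3-enoate
Product: 8 benzyl 3-[(tert-butyldimethylsilyl)oxy]-6-[bis(tert-butoxycarbonyl)methyl]-8-oxabicyclo[3.2.1]octa-2,6-diene-2-carboxylate, via divinylcyclopropane 7 (not isolated)
Conditions: Rh2(PTAD)4 (1 mol %; ligand antipode chosen for 8 as drawn), hexanes, −40 °C → rt, slow addition of 6 to 3 (1.5 equiv)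
Reagents that add atoms: none
Why: In this rhodium-carbenoid formal (4+3) cycloaddition (tandem cyclopropanation/Cope rearrangement) the carbenoid should cyclopropanate the unhindered C4=C5 bond of the furan remote from the malonyl group, the cis-divinylcyclopropane rearranges through a boat transition state, and the chiral carboxylate ligands select the furan face so that both bridgeheads (C6 and C9) are set together.

Step 5
Reactants: 8 benzyl 3-[(tert-butyldimethylsilyl)oxy]-6-[bis(tert-butoxycarbonyl)methyl]-8-oxabicyclo[3.2.1]octa-2,6-diene-2-carboxylate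
Product: 9 benzyl 6-endo-[bis(tert-butoxycarbonyl)methyl]-3-[(tert-butyldimethylsilyl)oxy]-8-oxabicyclo[3.2.1]oct-2-ene-2-carboxylate
Conditions: H2 (1 atm), 10% Pd/C, Ph2S (catalytic), EtOAc, rt
Reagents that add atoms: none
Why: Hydrogenation on sulfide-poisoned palladium spares the benzyl ester and the tetrasubstituted push–pull enol ether and should add H2 to the strained C7=C8 bond from the exo (β) face, which leaves the malonyl group endo (α) and sets C7.

Step 6
Reactants: 9 benzyl 6-endo-[bis(tert-butoxycarbonyl)methyl]-3-[(tert-butyldimethylsilyl)oxy]-8-oxabicyclo[3.2.1]oct-2-ene-2-carboxylate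
Product: 10 benzyl 6-endo-[bis(tert-butoxycarbonyl)methyl]-2-methyl-3-oxo-8-oxabicyclo[3.2.1]octane-2-carboxylate (2-methyl β)
Conditions: Bu4NF (1.05 equiv), MeI (5 equiv), THF, −78 → 0 °C
Reagents that add atoms: iodomethane, CI
Why: Fluoride unmasks the β-keto ester enolate, the most acidic site, which is C-methylated at C10 (enolate alkylation, methyl expected on the open β face, although this centre is reset in step 7).

Step 7
Reactants: 10 benzyl 6-endo-[bis(tert-butoxycarbonyl)methyl]-2-methyl-3-oxo-8-oxabicyclo[3.2.1]octane-2-carboxylate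
Product: 12 di-tert-butyl 2-(2-methyl-3-oxo-8-oxabicyclo[3.2.1]octan-6-endo-yl)propanedioate (C10 methyl α-equatorial), via β-keto acid 11 (not isolated)
Conditions: H2 (1 atm), 10% Pd/C, EtOAc, rt; then 50 °C
Reagents that add atoms: none
Why: Hydrogenolysis of the benzyl ester gives a β-keto acid that decarboxylates through its enol under neutral conditions, and ketonisation by protonation from the exo face (also the thermodynamic outcome) should place the C10 methyl equatorial (α).

Step 8
Reactants: 12 di-tert-butyl 2-(2-methyl-3-oxo-8-oxabicyclo[3.2.1]octan-6-endo-yl)propanedioate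
Product: 13 di-tert-butyl 2-(4-hydroxy-2-methyl-3-oxo-8-oxabicyclo[3.2.1]octan-6-endo-yl)propanedioate (C5 hydroxyl β-axial)
Conditions: KN(SiMe3)2 (2.2 equiv), THF, −78 °C; racemic 2-(phenylsulfonyl)-3-phenyloxaziridine (1.2 equiv), −78 °C; aq. NH4Cl
Reagents that add atoms: 2-(phenylsulfonyl)-3-phenyloxaziridine, O=S(=O)(c1ccccc1)N1OC1c1ccccc1
Why: In this Davis enolate hydroxylation the first equivalent of base masks the malonate as its enolate, the second gives the kinetic ketone enolate at the C5 methylene and not at the C10 methine, and the oxaziridine should attack the β face because the α face is covered by the ethano bridge and the endo malonyl group, which sets the axial C5 hydroxyl.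

Step 9
Reactants: 13 di-tert-butyl 2-(4-hydroxy-2-methyl-3-oxo-8-oxabicyclo[3.2.1]octan-6-endo-yl)propanedioate; 14 (R)-2-methylbutanoic acid
Product: 15 di-tert-butyl 2-{2-methyl-4-[(2R)-2-methylbutanoyloxy]-3-oxo-8-oxabicyclo[3.2.1]octan-6-endo-yl}propanedioate
Conditions: DCC, DMAP (catalytic), CH2Cl2, 0 °C → rt
Reagents that add atoms: none
Why: Steglich esterification of the secondary α-ketol hydroxyl with the α-branched acid proceeds under conditions that should not epimerise the acid, and it is done while C1 is still a flat carbonyl and the hydroxyl is least hindered.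

Step 10
Reactants: 16 (S)-but-3-yn-2-ol
Product: 17 (S)-tert-butyl(but-3-yn-2-yloxy)diphenylsilane
Conditions: TBDPSCl, imidazole, DMF, rt
Reagents that add atoms: tert-butyl(chloro)diphenylsilane, CC(C)(C)[Si](Cl)(c1ccccc1)c1ccccc1
Why: Standard silylation of a secondary alcohol, the acid-robust TBDPS group being chosen to survive steps 13 and 14 and the C4 stereocentre being bought.

Step 11
Reactants: 15 di-tert-butyl 2-{2-methyl-4-[(2R)-2-methylbutanoyloxy]-3-oxo-8-oxabicyclo[3.2.1]octan-6-endo-yl}propanedioate; 17 (S)-tert-butyl(but-3-yn-2-yloxy)diphenylsilane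
Product: 18 di-tert-butyl 2-{3-[(3S)-3-(tert-butyldiphenylsilyloxy)but-1-yn-1-yl]-3-hydroxy-2-methyl-4-[(2R)-2-methylbutanoyloxy]-8-oxabicyclo[3.2.1]octan-6-endo-yl}propanedioate (C1 hydroxyl α-axial)
Conditions: 17 (2.6 equiv), n-BuLi (2.5 equiv), THF, −78 °C; CeCl3; then 15, −78 → −40 °C; aq. NH4Cl
Reagents that add atoms: none
Why: In this 1,2-addition of a cerium acetylide one equivalent deprotonates and thereby protects the malonate, the hindered α-branched ester should be spared at low temperature, and the slim nucleophile should attack C1 from the β face because the α face is blocked by the ethano bridge and the endo malonyl group, so that the new hydroxyl is axial (α).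

Step 12
Reactants: 18 di-tert-butyl 2-{3-[(3S)-3-(tert-butyldiphenylsilyloxy)but-1-yn-1-yl]-3-hydroxy-2-methyl-4-[(2R)-2-methylbutanoyloxy]-8-oxabicyclo[3.2.1]octan-6-endo-yl}propanedioate
Product: 20 di-tert-butyl 2-{3-[(3S)-3-(tert-butyldiphenylsilyloxy)butanoyl]-3-hydroxy-2-methyl-4-[(2R)-2-methylbutanoyloxy]-8-oxabicyclo[3.2.1]octan-6-endo-yl}propanedioate, via alkylidene carbonate 19 (not isolated)
Conditions: AgOAc (10 mol %), DBU, CO2 (1 atm), MeCN, rt; then H2O, 60 °C
Reagents that add atoms: carbon dioxide, O=C=O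
Why: Silver-catalysed carboxylative cyclisation of the tertiary propargylic alcohol (5-exo-dig attack of the carbonate oxygen on C2) followed by hydrolysis and loss of CO2 is a regiospecific formal hydration that places the ketone at C2 next to the carbinol, the silylated C4 oxygen being unable to compete.

Step 13
Reactants: 20 di-tert-butyl 2-{3-[(3S)-3-(tert-butyldiphenylsilyloxy)butanoyl]-3-hydroxy-2-methyl-4-[(2R)-2-methylbutanoyloxy]-8-oxabicyclo[3.2.1]octan-6-endo-yl}propanedioate
Product: 22 2-{3-[(3S)-3-(tert-butyldiphenylsilyloxy)butanoyl]-3-hydroxy-2-methyl-4-[(2R)-2-methylbutanoyloxy]-8-oxabicyclo[3.2.1]octan-6-endo-yl}prop-2-enoic acid, via malonic acid 21 (not isolated)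
Conditions: TFA–CH2Cl2–H2O (10:10:1), 0 °C → rt; concentrate; 37% aq. HCHO, Et2NH, THF, rt → 50 °C
Reagents that add atoms: formaldehyde, C=O
Why: Acidolysis of both tert-butyl esters followed by Mannich condensation of the malonic acid with formaldehyde and decarboxylative elimination (the classical malonic acid methylenation) should deliver the 2-substituted acrylic acid without strong base, the TBDPS ether and the ether bridge being expected to survive aqueous TFA.

Step 14
Reactants: 22 2-{3-[(3S)-3-(tert-butyldiphenylsilyloxy)butanoyl]-3-hydroxy-2-methyl-4-[(2R)-2-methylbutanoyloxy]-8-oxabicyclo[3.2.1]octan-6-endo-yl}prop-2-enoic acid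
Product: 23 O4-tert-butyldiphenylsilyl ether of the target (cis-fused 12,6-olide with free C9 and C1 hydroxyls)
Conditions: Tf2NH (20 mol %), CH2Cl2–(CF3)2CHOH (4:1), 0 → 40 °C
Reagents that add atoms: none
Why: Tf2NH protonates the bridging ether oxygen, the most basic site, and the carbonyl oxygen of the endo acrylic acid on C7 attacks C6 from the α face anti to the departing oxygen (intramolecular SN2 acidolysis of the ether), after which loss of a proton gives the lactone and returns the catalyst. The closest known reactions are the acetolysis of 7-oxanorbornane and 8-oxabicyclo[3.2.1]octane bridges and the acid-induced lactonisation of endo carboxylic acids of such bridged ethers. The γ-lactone closes in the 5-exo-tet mode, while the cycloheptane is not closed but unveiled by cleavage of the C6–O bond of the bicycle. C6 is set by inversion (lactone oxygen α, cis to the C7 side chain) and C9 keeps the bridge oxygen as its β hydroxyl with retention, so the 1,4-trans relationship of the two oxygens follows directly from the bridge. The step needs attack at C6 and not at C9, and by the carboxyl group and not by another nucleophile: the endo chain can reach only the rear of C6, the C5 ester is syn to the bridge and cannot participate, the C1 hydroxyl could only form an oxetane, and the Tf2N– counter-ion is non-nucleophilic. Any loss of the silyl ether at this stage only anticipates step 15.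

Step 15
Reactants: 23 O4-tert-butyldiphenylsilyl ether of the target
Product: 24 CNP0291806.3 (1,4,9-trihydroxy-5-[(2R)-2-methylbutanoyloxy]-2-oxoxanth-11(13)-en-12,6-olide; 1S,4S,5S,6R,7S,9R,10S)
Conditions: HF·pyridine, pyridine, THF, 0 °C → rt
Reagents that add atoms: none
Why: Buffered HF·pyridine cleaves the TBDPS ether and should leave the esters, the α-methylene lactone and the β-hydroxy ketone untouched.

Compound list
1 | 3-bromofuran | Brc1ccoc1 | starting material
2 | di-tert-butyl propanedioate (di-tert-butyl malonate) | CC(C)(C)OC(=O)CC(=O)OC(C)(C)C | starting material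
3 | di-tert-butyl 2-(furan-3-yl)propanedioate | CC(C)(C)OC(=O)C(c1ccoc1)C(=O)OC(C)(C)C | intermediate
4 | benzyl 3-oxobutanoate | CC(=O)CC(=O)OCc1ccccc1 | starting material
5 | benzyl 2-diazo-3-oxobutanoate | CC(=O)C(=[N+]=[N-])C(=O)OCc1ccccc1 | intermediate
6 | benzyl 3-[(tert-butyldimethylsilyl)oxy]-2-diazobut-3-enoate | C=C(O[Si](C)(C)C(C)(C)C)C(=[N+]=[N-])C(=O)OCc1ccccc1 | intermediate
7 | divinylcyclopropane: benzyl 4-[bis(tert-butoxycarbonyl)methyl]-6-{1-[(tert-butyldimethylsilyl)oxy]ethenyl}-2-oxabicyclo[3.1.0]hex-3-ene-6-carboxylate (siloxyvinyl group endo) | O1C=C(C(C(=O)OC(C)(C)C)C(=O)OC(C)(C)C)[C@H]2[C@@H]1[C@@]2(C(=O)OCc3ccccc3)C(=C)O[Si](C)(C)C(C)(C)C | intermediate (not isolated)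
8 | benzyl 3-[(tert-butyldimethylsilyl)oxy]-6-[bis(tert-butoxycarbonyl)methyl]-8-oxabicyclo[3.2.1]octa-2,6-diene-2-carboxylate | O1[C@H]2C(C(C(=O)OC(C)(C)C)C(=O)OC(C)(C)C)=C[C@@H]1C(C(=O)OCc3ccccc3)=C(O[Si](C)(C)C(C)(C)C)C2 | intermediate
9 | benzyl 6-endo-[bis(tert-butoxycarbonyl)methyl]-3-[(tert-butyldimethylsilyl)oxy]-8-oxabicyclo[3.2.1]oct-2-ene-2-carboxylate | O1[C@H]2[C@H](C(C(=O)OC(C)(C)C)C(=O)OC(C)(C)C)C[C@@H]1C(C(=O)OCc3ccccc3)=C(O[Si](C)(C)C(C)(C)C)C2 | intermediate
10 | benzyl 6-endo-[bis(tert-butoxycarbonyl)methyl]-2-methyl-3-oxo-8-oxabicyclo[3.2.1]octane-2-carboxylate (2-methyl β) | O1[C@H]2[C@H](C(C(=O)OC(C)(C)C)C(=O)OC(C)(C)C)C[C@@H]1[C@](C)(C(=O)OCc3ccccc3)C(=O)C2 | intermediate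
11 | β-keto acid: 6-endo-[bis(tert-butoxycarbonyl)methyl]-2-methyl-3-oxo-8-oxabicyclo[3.2.1]octane-2-carboxylic acid | O1[C@H]2[C@H](C(C(=O)OC(C)(C)C)C(=O)OC(C)(C)C)C[C@@H]1[C@](C)(C(=O)O)C(=O)C2 | intermediate (not isolated)
12 | di-tert-butyl 2-(2-methyl-3-oxo-8-oxabicyclo[3.2.1]octan-6-endo-yl)propanedioate (C10 methyl α, equatorial) | O1[C@H]2[C@H](C(C(=O)OC(C)(C)C)C(=O)OC(C)(C)C)C[C@@H]1[C@H](C)C(=O)C2 | intermediate
13 | di-tert-butyl 2-(4-hydroxy-2-methyl-3-oxo-8-oxabicyclo[3.2.1]octan-6-endo-yl)propanedioate (C5 hydroxyl β, axial) | O1[C@H]2[C@H](C(C(=O)OC(C)(C)C)C(=O)OC(C)(C)C)C[C@@H]1[C@H](C)C(=O)[C@H]2O | intermediate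
14 | (R)-2-methylbutanoic acid | CC[C@@H](C)C(=O)O | starting material
15 | di-tert-butyl 2-{2-methyl-4-[(2R)-2-methylbutanoyloxy]-3-oxo-8-oxabicyclo[3.2.1]octan-6-endo-yl}propanedioate | O1[C@H]2[C@H](C(C(=O)OC(C)(C)C)C(=O)OC(C)(C)C)C[C@@H]1[C@H](C)C(=O)[C@H]2OC(=O)[C@H](C)CC | intermediate
16 | (S)-but-3-yn-2-ol | C#C[C@H](C)O | starting material
17 | (S)-tert-butyl(but-3-yn-2-yloxy)diphenylsilane | C#C[C@H](C)O[Si](c1ccccc1)(c1ccccc1)C(C)(C)C | intermediate
18 | tertiary propargylic alcohol: di-tert-butyl 2-{3-[(3S)-3-(tert-butyldiphenylsilyloxy)but-1-yn-1-yl]-3-hydroxy-2-methyl-4-[(2R)-2-methylbutanoyloxy]-8-oxabicyclo[3.2.1]octan-6-endo-yl}propanedioate (C1 hydroxyl α, alkynyl β) | O1[C@H]2[C@H](C(C(=O)OC(C)(C)C)C(=O)OC(C)(C)C)C[C@@H]1[C@H](C)[C@@](O)(C#C[C@H](C)O[Si](c3ccccc3)(c3ccccc3)C(C)(C)C)[C@H]2OC(=O)[C@H](C)CC | intermediate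
19 | alkylidene carbonate: spiro (Z)-5-alkylidene-1,3-dioxolan-2-one formed from the C1 oxygen and C2 of 18 | O1[C@H]2[C@H](C(C(=O)OC(C)(C)C)C(=O)OC(C)(C)C)C[C@@H]1[C@H](C)[C@@](O3)(/C(OC3=O)=C/[C@H](C)O[Si](c4ccccc4)(c4ccccc4)C(C)(C)C)[C@H]2OC(=O)[C@H](C)CC | intermediate (not isolated)
20 | α-hydroxy ketone: di-tert-butyl 2-{3-[(3S)-3-(tert-butyldiphenylsilyloxy)butanoyl]-3-hydroxy-2-methyl-4-[(2R)-2-methylbutanoyloxy]-8-oxabicyclo[3.2.1]octan-6-endo-yl}propanedioate | O1[C@H]2[C@H](C(C(=O)OC(C)(C)C)C(=O)OC(C)(C)C)C[C@@H]1[C@H](C)[C@@](O)(C(=O)C[C@H](C)O[Si](c3ccccc3)(c3ccccc3)C(C)(C)C)[C@H]2OC(=O)[C@H](C)CC | intermediate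
21 | malonic acid: the propanedioic acid corresponding to 20 | O1[C@H]2[C@H](C(C(=O)O)C(=O)O)C[C@@H]1[C@H](C)[C@@](O)(C(=O)C[C@H](C)O[Si](c3ccccc3)(c3ccccc3)C(C)(C)C)[C@H]2OC(=O)[C@H](C)CC | intermediate (not isolated)
22 | 2-{3-[(3S)-3-(tert-butyldiphenylsilyloxy)butanoyl]-3-hydroxy-2-methyl-4-[(2R)-2-methylbutanoyloxy]-8-oxabicyclo[3.2.1]octan-6-endo-yl}prop-2-enoic acid | O1[C@H]2[C@H](C(=C)C(=O)O)C[C@@H]1[C@H](C)[C@@](O)(C(=O)C[C@H](C)O[Si](c3ccccc3)(c3ccccc3)C(C)(C)C)[C@H]2OC(=O)[C@H](C)CC | intermediate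
23 | O4-tert-butyldiphenylsilyl ether of the target | C=C1C(=O)O[C@@H]2[C@H]1C[C@@H](O)[C@H](C)[C@@](O)(C(=O)C[C@H](C)O[Si](c3ccccc3)(c3ccccc3)C(C)(C)C)[C@H]2OC(=O)[C@H](C)CC | intermediate
24 | CNP0291806.3 | C=C1C(=O)O[C@@H]2[C@H]1C[C@@H](O)[C@H](C)[C@@](O)(C(=O)C[C@H](C)O)[C@H]2OC(=O)[C@H](C)CC | target

Total step count: 15. Longest linear sequence: 13 steps (from 4 to 24: steps 2 to 9 and 11 to 15).

Steps most likely to fail

Step 14. The carboxyl group may be too poor a nucleophile to displace the protonated bridge oxygen at C6, a secondary centre next to the C5 acyloxy group. Under more forcing acid the silyloxy ketone may lose silanol, or the acid may be captured by the nearby tertiary C1 hydroxyl. The fallback sets out from 22 and returns at 23. Me2BBr in CH2Cl2 at −78 °C cleaves the bridge by bromide attack at the less hindered, electronically undeactivated C9 with inversion, giving the C9 α-bromo C6 β-hydroxy acid F1. Intramolecular Mitsunobu lactonisation (PPh3, DIAD, THF) then forms the same C6–O lactone bond with inversion at C6 and gives the bromo lactone F2. Displacement of the bromide with KNO2 in DMF (inversion, the nitrite ester being hydrolysed on work-up) gives 23.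

Step 4. The bulky malonyl group on the furan may slow the carbenoid addition, erode facial discrimination by the catalyst or favour ring-opening of the furan over the cyclopropanation/Cope sequence. The fallback sets out from 1 and 6 and returns at 8. The same rhodium-catalysed annulation is run on 3-bromofuran 1, whose small substituent still steers the carbenoid to the distal double bond, to give the alkenyl bromide F3. Palladium-catalysed coupling of F3 with the sodium enolate of 2 [Pd(dba)2, P(t-Bu)3, THF, 60 °C] then installs the malonyl group and gives 8.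

Step 12. The crowded axial tertiary alkoxide may not be carboxylated, or the internal alkyne may cyclise too slowly, so that base-induced loss of silanol from the side chain or isomerisation of the propargylic alcohol intervenes. The fallback sets out from 15, replaces steps 11 and 12, and returns at 20.
- Lithiated 1-methoxybuta-1,2-diene (n-BuLi, THF, −78 °C, excess) adds to the C1 ketone of 15 from the β face to give the allenyl carbinol F4.
- Oxalic acid in THF–H2O hydrolyses the enol ether to the (E)-enone F5.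
- Copper-catalysed enantioselective conjugate borylation [CuCl, NaOt-Bu, a Josiphos ligand of the antipode that leads to the (S)-carbinol, B2pin2, MeOH, THF] gives the β-boryl ketone F6.
- Oxidation with NaBO3 gives the β-hydroxy ketone F7.
- TBDPSCl and imidazole silylate the secondary hydroxyl to give 20.

Further compounds
F1 | step 14 | bromo hydroxy acid: 22 with the bridge opened (C9 α-bromide, C6 β-hydroxyl) | O[C@H]1[C@H](C(=C)C(=O)O)C[C@H](Br)[C@H](C)[C@@](O)(C(=O)C[C@H](C)O[Si](c2ccccc2)(c2ccccc2)C(C)(C)C)[C@H]1OC(=O)[C@H](C)CC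
F2 | step 14 | bromo lactone: 23 with an α-bromide in place of the C9 hydroxyl | C=C1C(=O)O[C@@H]2[C@H]1C[C@H](Br)[C@H](C)[C@@](O)(C(=O)C[C@H](C)O[Si](c3ccccc3)(c3ccccc3)C(C)(C)C)[C@H]2OC(=O)[C@H](C)CC
F3 | step 4 | benzyl 6-bromo-3-[(tert-butyldimethylsilyl)oxy]-8-oxabicyclo[3.2.1]octa-2,6-diene-2-carboxylate | O1[C@H]2C(Br)=C[C@@H]1C(C(=O)OCc3ccccc3)=C(O[Si](C)(C)C(C)(C)C)C2
F4 | step 12 | allenyl carbinol: C1 adduct of 15 with 1-methoxybuta-1,2-dien-1-yl (C1 hydroxyl α, mixture of allene epimers) | O1[C@H]2[C@H](C(C(=O)OC(C)(C)C)C(=O)OC(C)(C)C)C[C@@H]1[C@H](C)[C@@](O)(C(OC)=C=CC)[C@H]2OC(=O)[C@H](C)CC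
F5 | step 12 | (E)-enone: C1 hydroxy C1 (E)-but-2-enoyl compound | O1[C@H]2[C@H](C(C(=O)OC(C)(C)C)C(=O)OC(C)(C)C)C[C@@H]1[C@H](C)[C@@](O)(C(=O)/C=C/C)[C@H]2OC(=O)[C@H](C)CC
F6 | step 12 | β-boryl ketone: C4 pinacolboronate | O1[C@H]2[C@H](C(C(=O)OC(C)(C)C)C(=O)OC(C)(C)C)C[C@@H]1[C@H](C)[C@@](O)(C(=O)C[C@H](C)B3OC(C)(C)C(C)(C)O3)[C@H]2OC(=O)[C@H](C)CC
F7 | step 12 | β-hydroxy ketone: desilyl 20 | O1[C@H]2[C@H](C(C(=O)OC(C)(C)C)C(=O)OC(C)(C)C)C[C@@H]1[C@H](C)[C@@](O)(C(=O)C[C@H](C)O)[C@H]2OC(=O)[C@H](C)CC
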